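## Structural features

The target is a flavan: a benzene ring A fused at C4a/C8a to a dihydropyran ring C (O1, C2, C3, C4), with a 2,4-dihydroxyphenyl ring B on C2. Ring A is substituted at every position except C6: hydroxyl at C5, methoxyl at C7, a 3-methylbut-2-enyl (prenyl) chain at C8 and the ring oxygen O1 at C8a, so the prenyl group lies between the methoxyl and O1. C2 is the only stereocentre, has the S configuration (O1 > C1' > C3 > H) and has no stereogenic neighbour. C2 is a benzylic ether carbon whose aryl group carries ortho and para hydroxyls, so acid or a warm phenoxide can open C2–O1 to a quinone methide and racemise it. The prenyl alkene is sensitive to acid, electrophiles and hydrogenation, and the free phenols to oxidation. The real difficulties are (a) creating the lone C2 centre with absolute control, (b) telling O1 apart from the C5 oxygen, which decides whether the prenyl group ends up at C8 or C6, and (c) finishing under conditions that C2 and the prenyl group tolerate. The key step exploits the C2–H bond, which is benzylic to the electron-rich ring B and alpha to O1: with C4 temporarily a carbonyl on ring A, a carbene at C3 can insert into that bond, closing ring C and setting C2 in one operation.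

## Logic of the disconnections

**15 to 14.** The two ring-B O–H bonds are taken back to O–Si bonds. Silyl ethers are chosen because fluoride removes them without acid. The forward step must free two phenols cold and buffered, so that no phenoxide opens C2–O1.

**14 to 11.** The C4 methylene is traced back to a C4 carbonyl and the O5–H to an O5 tert-butyl carbonate. This adds an oxygen that the target lacks, but the carbonyl is what allows C3 to become a carbene carbon, and the adjacent carbonate is the device that deletes it. On hydride reduction the C4 alkoxide of 12 takes over the carbonate, the O5 phenoxide expels it to give 13, and a second hydride gives 14. The demand is that ketone reduction outruns both carbonate cleavage and base-induced opening of ring C.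

**11 to 10.** The C2–C3 bond is cut. This opens ring C, removes the only stereocentre and leaves an achiral aryl benzyl ether with a diazoacetyl group. The gain is large: both remaining pieces are flat aromatics joined by an ether. The demand is a catalyst that prefers the C2–H bond over the O1 lone pair and distinguishes the two enantiotopic hydrogens.

**10 to 8.** The C3=N2 unit is taken back to the methyl group of an aryl methyl ketone, through 9. The demand is enolisation next to an aryl carbonate. A tert-butyl carbonate is used rather than an ethyl carbonate for two reasons. A ketone enolate attacks a small ortho carbonate at carbon (Baker–Venkataraman-type transfer), which the tert-butyl group hinders. The bulkier acylating agent also distinguishes the two phenols of 3 better.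

**8 to 4 and 7.** The O1–CH2 bond is cut, which separates ring A from ring B and makes the route convergent. The demand is etherification of a hindered, hydrogen-bonded phenol under neutral conditions, because base would remove the carbonate and acid would ionise the electron-rich benzyl unit.

**7 to 6 to 5.** The benzylic C–O–H is traced to the aldehyde, and the two O–Si bonds to the free phenols of a commercial aldehyde. The demand is only that reduction is done cold so that silicon does not migrate to the new alkoxide.

**4 to 3.** The O5–C(=O) bond is cut. The demand is site selectivity: the carbonate must go on the phenol flanked by C6–H and not on the one flanked by the prenyl group, since the latter must remain free to become O1.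

**3 to 1 and 2.** The C8–CH2 bond of the prenyl group is cut. Because 1 is symmetric, its two open ring positions are equivalent and C-alkylation can give only one mono-prenyl isomer. The demand is C- over O-alkylation and mono- over bis-alkylation.

## Other disconnections considered

**Alternative 1:** ring A is built last, by benzannulation.
- **Cut:** C4a–C5, C8–C8a and C5–C6 of ring A; ring C is closed afterwards by O1–C2 etherification.
- **Forward key step:** heating 3-methoxy-2-prenylcyclobutenone A1 with the chiral siloxyalkyne A2. A1 opens to a vinylketene, adds to A2 by [2+2], reopens and closes by 6π electrocyclisation to the pentasubstituted phenol A3.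
- **In favour:** the positions of all five ring-A substituents follow from the connectivity of A1 and A2, and the two phenolic oxygens emerge already differentiated (one free, one silylated). On this point it is better than the chosen plan, which depends on a selective acylation (step 2). The carbinol centre of A2 comes from a well-understood ketone reduction, and no C4 oxygen has to be deleted.
- **Against:** neither A1 nor A2 is commercial and each needs several steps. In A3 the free phenol is O5 while O1 is silylated, so the protection pattern must be inverted before ring closure. Ring C is then closed by substitution with inversion at a carbinol benzylic to a 2,4-dioxygenated ring, where ionisation can erode the configuration. The methoxymethyl ethers need acid for removal, which the C2–O1 bond and the prenyl group tolerate poorly.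
- **Comparison:** convergence is equal. The individual reactions are better precedented than the carbene insertion. The stereocentre, however, is exposed in a late substitution, whereas in the chosen plan C2 is never a leaving-group carbon. The chosen plan is clearly shorter.

**Alternative 2:** ring C by asymmetric ortho-quinone methide cycloaddition.
- **Cut:** C3–C4 and O1–C2.
- **Forward key step:** a chiral phosphoric acid dehydrates the ring-A hydroxybenzyl alcohol A4 to its ortho-quinone methide, which adds the 2-hydroxystyrene A5 in a [4+2] sense to give the flavan A6.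
- **In favour:** ring C and C2 are made in one step at the correct oxidation level, with no diazo compound and no C4 oxygen to remove. The ortho hydroxyl that the catalyst needs for hydrogen bonding belongs to the target. On step economy and atom economy it is better than the chosen plan.
- **Against:** the methide carbon (C4) carries no substituent, so the quinone methide is less stabilised and more prone to oligomerise, and enantiocontrol for such methides is less secure than for aryl-substituted ones. Acid together with an electron-rich vinylphenol and a prenyl group invites cationic side reactions. The same acid can re-ionise C2–O1 of A6 and erode its purity. A4 still requires the two ring-A phenols to be told apart.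
- **Comparison:** both plans rest on an enantioselective step without close precedent for this substitution pattern, so they are equal on that count. Alternative 2 is shorter. The chosen plan closes the ring under neutral conditions that neither the prenyl group nor the new stereocentre can feel.

**Alternative 3:** ring C by gold-catalysed hydroarylation.
- **Cut:** C4–C4a.
- **Forward key step:** Ph3PAuNTf2 activates the terminal alkyne of the chiral aryl propargyl ether A7, and C4a attacks the terminal carbon in a 6-endo sense to give the 2H-chromene A8.
- **In favour:** C2 is set before ring closure by established asymmetric chemistry, and the ring-forming step does not touch it. This separation of stereogenesis from ring formation is better, in predictability, than the chosen plan. Only one ortho position of the aryl ether is open, so regiochemistry is certain.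
- **Against:** A7 requires etherification of a hindered phenol with a secondary, benzylic and propargylic electrophile that ionises easily. A8 can open by 6π electrocyclic ring-opening and reclose, scrambling C2. The C3=C4 bond must be reduced beside the prenyl alkene (diimide or RhCl(PPh3)3/H2). Two kinds of protecting group must be removed, and gold may engage the prenyl alkene.
- **Comparison:** step count is about equal, and both plans need one redox correction after ring closure (alkene reduction against carbonyl deletion), so they are equal there. The chosen plan gives the saturated C2–C3 bond directly and avoids a configurationally labile chromene.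

Key step: step 7

Assumption: the tert-leucinate catalyst, as the required enantiomer, is taken to give a useful level of induction at C2.

## Route

Step 1
Reactants: 1 2',6'-dihydroxy-4'-methoxyacetophenone; 2 prenyl bromide (1-bromo-3-methylbut-2-ene)
Product: 3 1-[2,6-dihydroxy-4-methoxy-3-(3-methylbut-2-en-1-yl)phenyl]ethanone
Conditions: 2 (1.0 equiv), 10% aq. KOH, 0 °C → rt
Reagents that add atoms: none
Why: C-alkylation of an ambident phenoxide; in water the resorcinol-type dianion reacts at carbon, and the two open ring positions of symmetric 1 are equivalent, so only one mono-C-prenyl isomer can form; O-prenylated and doubly alkylated material is separated.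

Step 2
Reactants: 3 1-[2,6-dihydroxy-4-methoxy-3-(3-methylbut-2-en-1-yl)phenyl]ethanone
Product: 4 tert-butyl [2-acetyl-3-hydroxy-5-methoxy-4-(3-methylbut-2-en-1-yl)phenyl] carbonate
Conditions: Boc2O (1.05 equiv), iPr2NEt, DMAP (5 mol%), CH2Cl2, −20 → 0 °C
Reagents that add atoms: di-tert-butyl dicarbonate, CC(C)(C)OC(=O)OC(=O)OC(C)(C)C
Why: DMAP-catalysed O-acylation; the bulky acylpyridinium should choose the phenol flanked by a ring hydrogen over the one buttressed by the prenyl group, and the remaining hydroxyl, locked in a hydrogen bond to the acetyl group, resists a second acylation.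

Step 3
Reactants: 5 2,4-dihydroxybenzaldehyde
Product: 6 2,4-bis(triisopropylsilyloxy)benzaldehyde
Conditions: TIPSCl (2.4 equiv), imidazole, DMF, rt → 40 °C
Reagents that add atoms: chlorotriisopropylsilane, CC(C)[Si](Cl)(C(C)C)C(C)C
Why: Standard imidazole-mediated silylation of phenols; the chelated 2-hydroxyl reacts more slowly, hence the excess and gentle warming.

Step 4
Reactants: 6 2,4-bis(triisopropylsilyloxy)benzaldehyde
Product: 7 [2,4-bis(triisopropylsilyloxy)phenyl]methanol
Conditions: NaBH4, THF/MeOH, 0 °C; aq. NH4Cl
Reagents that add atoms: none
Why: Borohydride reduction of an aryl aldehyde; a short, cold reaction with a buffered quench keeps the bulky silyl group from migrating from the ortho oxygen to the new alkoxide.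

Step 5
Reactants: 4 tert-butyl [2-acetyl-3-hydroxy-5-methoxy-4-(3-methylbut-2-en-1-yl)phenyl] carbonate; 7 [2,4-bis(triisopropylsilyloxy)phenyl]methanol
Product: 8 tert-butyl {2-acetyl-3-[2,4-bis(triisopropylsilyloxy)benzyloxy]-5-methoxy-4-(3-methylbut-2-en-1-yl)phenyl} carbonate
Conditions: PPh3, DIAD, THF, 0 °C → rt
Reagents that add atoms: none
Why: Mitsunobu etherification; the ortho-acyl phenol is acidic enough to protonate the betaine, the primary benzylic oxyphosphonium is displaced readily even by a hindered phenoxide, and the neutral medium spares the aryl carbonate and the silyl ethers.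

Step 6
Reactants: 8 tert-butyl {2-acetyl-3-[2,4-bis(triisopropylsilyloxy)benzyloxy]-5-methoxy-4-(3-methylbut-2-en-1-yl)phenyl} carbonate
Product: 10 tert-butyl {3-[2,4-bis(triisopropylsilyloxy)benzyloxy]-2-(diazoacetyl)-5-methoxy-4-(3-methylbut-2-en-1-yl)phenyl} carbonate, via trifluoroacetyl diketone 9 (not isolated)
Conditions: LiN(SiMe3)2 (1.1 equiv), THF, −78 °C; CF3CO2CH2CF3 (1.2 equiv), −78 °C, 10 min; aq. NH4Cl; then 4-AcNHC6H4SO2N3, Et3N, H2O (1 equiv), MeCN, rt
Reagents that add atoms: 4-acetamidobenzenesulfonyl azide, CC(=O)Nc1ccc(cc1)S(=O)(=O)N=[N+]=[N-] (the two diazo nitrogens of 10); 2,2,2-trifluoroethyl trifluoroacetate, O=C(OCC(F)(F)F)C(F)(F)F (the trifluoroacetyl group of 9, lost again before 10)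
Why: Detrifluoroacetylative diazo transfer; the kinetic lithium enolate of the methyl ketone is trapped within minutes at −78 °C, before it can attack the hindered tert-butyl carbonate, and the activated diketone 9 then accepts the diazo group from the sulfonyl azide while the trifluoroacetyl group leaves on the sulfonamide nitrogen.

Step 7
Reactants: 10 tert-butyl {3-[2,4-bis(triisopropylsilyloxy)benzyloxy]-2-(diazoacetyl)-5-methoxy-4-(3-methylbut-2-en-1-yl)phenyl} carbonate
Product: 11 tert-butyl {(2S)-2-[2,4-bis(triisopropylsilyloxy)phenyl]-7-methoxy-8-(3-methylbut-2-en-1-yl)-4-oxochroman-5-yl} carbonate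
Conditions: Rh2(PTTL)4 (2 mol%, the enantiomer that gives (2S)-11), CH2Cl2, 0 °C, 10 added over 2 h (final ≤0.02 M)
Reagents that add atoms: none
Why: Loss of N2 from 10 on the dirhodium core gives an electrophilic acceptor carbene at C3, which takes up the hydridic C2–H of the aryl benzyl ether through a three-centre, hydride-transfer-like transition state in which C3–C2 and C3–H form as C2–H breaks and the catalyst is released. The closest known reaction type is the chiral dirhodium carboxylate-catalysed C–H insertion of ortho-alkoxyaryl diazomethyl ketones next to the ether oxygen, which gives chroman-4-ones. Ring C closes by 1,6-insertion (C3, C4, C4a, C8a, O1, C2); the six-membered ring is enforced because the atom that would give a five-membered ring is the oxygen itself. The new stereocentre C2 is under catalyst control: the phthalimido and tert-butyl groups of the carboxylate ligands decide which of the two enantiotopic benzylic hydrogens is presented to the carbene, and no other stereocentre is present to interfere. The step needs chemoselectivity for C–H insertion over attack of the O1 lone pair (oxonium ylide and 1,2-benzyl shift), over carbonyl ylide formation and over alkene cyclopropanation. The substrate helps because the C–H bond is activated twice (alpha to O1 and benzylic to a ring with two silyloxy donors), O1 is a sterically shielded aryl ether between the prenyl and acyl groups, the O5 carbonate is a poor donor with no reachable C–H bond, and the prenyl alkene is meta to the acyl group and cannot reach the carbene. Slow addition keeps the diazo concentration low so that carbene dimerisation and intermolecular cyclopropanation do not compete.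

Step 8
Reactants: 11 tert-butyl {(2S)-2-[2,4-bis(triisopropylsilyloxy)phenyl]-7-methoxy-8-(3-methylbut-2-en-1-yl)-4-oxochroman-5-yl} carbonate
Product: 14 (2S)-2-[2,4-bis(triisopropylsilyloxy)phenyl]-7-methoxy-8-(3-methylbut-2-en-1-yl)chroman-5-ol, via flavan-4-ol carbonate 12 (not isolated), via ortho-quinone methide 13 (not isolated)
Conditions: NaBH4 (4 equiv), THF/H2O, 0 °C → rt; aq. NH4Cl
Reagents that add atoms: none
Why: Ortho-carbonate-assisted reductive deoxygenation of an ortho-hydroxyaryl ketone; hydride gives the C4 alkoxide 12, which takes over the carbonate through a six-membered transfer, the O5 phenoxide expels tert-butyl carbonate to give 13, and a second hydride adds at C4; C2 is not part of the quinone methide, so its configuration should be kept.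

Step 9
Reactants: 14 (2S)-2-[2,4-bis(triisopropylsilyloxy)phenyl]-7-methoxy-8-(3-methylbut-2-en-1-yl)chroman-5-ol
Product: 15 (2S)-2-(2,4-dihydroxyphenyl)-7-methoxy-8-(3-methylbut-2-en-1-yl)chroman-5-ol
Conditions: TBAF (2.2 equiv), AcOH (2.2 equiv), THF, 0 °C
Reagents that add atoms: none
Why: Fluoride cleavage of aryl silyl ethers; buffering with acetic acid and working cold keeps the ring-B phenols protonated, so that no phenoxide opens C2–O1 and no acid strong enough to ionise C2 or hydrate the prenyl group is present.

## Compound list

1 | 2',6'-dihydroxy-4'-methoxyacetophenone | CC(=O)c1c(O)cc(OC)cc1O | starting material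
2 | prenyl bromide (1-bromo-3-methylbut-2-ene) | CC(C)=CCBr | starting material
3 | 1-[2,6-dihydroxy-4-methoxy-3-(3-methylbut-2-en-1-yl)phenyl]ethanone | CC(=O)c1c(O)cc(OC)c(CC=C(C)C)c1O | intermediate
4 | tert-butyl [2-acetyl-3-hydroxy-5-methoxy-4-(3-methylbut-2-en-1-yl)phenyl] carbonate | CC(=O)c1c(OC(=O)OC(C)(C)C)cc(OC)c(CC=C(C)C)c1O | intermediate
5 | 2,4-dihydroxybenzaldehyde | O=Cc1ccc(O)cc1O | starting material
6 | 2,4-bis(triisopropylsilyloxy)benzaldehyde | O=Cc1ccc(O[Si](C(C)C)(C(C)C)C(C)C)cc1O[Si](C(C)C)(C(C)C)C(C)C | intermediate
7 | [2,4-bis(triisopropylsilyloxy)phenyl]methanol | OCc1ccc(O[Si](C(C)C)(C(C)C)C(C)C)cc1O[Si](C(C)C)(C(C)C)C(C)C | intermediate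
8 | tert-butyl {2-acetyl-3-[2,4-bis(triisopropylsilyloxy)benzyloxy]-5-methoxy-4-(3-methylbut-2-en-1-yl)phenyl} carbonate | COc1cc(OC(=O)OC(C)(C)C)c(C(C)=O)c(c1CC=C(C)C)OCc1ccc(O[Si](C(C)C)(C(C)C)C(C)C)cc1O[Si](C(C)C)(C(C)C)C(C)C | intermediate
9 | tert-butyl {3-[2,4-bis(triisopropylsilyloxy)benzyloxy]-5-methoxy-4-(3-methylbut-2-en-1-yl)-2-(4,4,4-trifluoro-3-oxobutanoyl)phenyl} carbonate (drawn as the diketone) | COc1cc(OC(=O)OC(C)(C)C)c(C(=O)CC(=O)C(F)(F)F)c(c1CC=C(C)C)OCc1ccc(O[Si](C(C)C)(C(C)C)C(C)C)cc1O[Si](C(C)C)(C(C)C)C(C)C | intermediate
10 | tert-butyl {3-[2,4-bis(triisopropylsilyloxy)benzyloxy]-2-(diazoacetyl)-5-methoxy-4-(3-methylbut-2-en-1-yl)phenyl} carbonate | COc1cc(OC(=O)OC(C)(C)C)c(C(=O)C=[N+]=[N-])c(c1CC=C(C)C)OCc1ccc(O[Si](C(C)C)(C(C)C)C(C)C)cc1O[Si](C(C)C)(C(C)C)C(C)C | intermediate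
11 | tert-butyl {(2S)-2-[2,4-bis(triisopropylsilyloxy)phenyl]-7-methoxy-8-(3-methylbut-2-en-1-yl)-4-oxochroman-5-yl} carbonate | COc1cc(OC(=O)OC(C)(C)C)c2c(c1CC=C(C)C)O[C@H](c1ccc(O[Si](C(C)C)(C(C)C)C(C)C)cc1O[Si](C(C)C)(C(C)C)C(C)C)CC2=O | intermediate
12 | tert-butyl {(2S)-2-[2,4-bis(triisopropylsilyloxy)phenyl]-4-hydroxy-7-methoxy-8-(3-methylbut-2-en-1-yl)chroman-5-yl} carbonate (both C4 epimers, formed as the alkoxide) | COc1cc(OC(=O)OC(C)(C)C)c2c(c1CC=C(C)C)O[C@H](c1ccc(O[Si](C(C)C)(C(C)C)C(C)C)cc1O[Si](C(C)C)(C(C)C)C(C)C)CC2O | intermediate
13 | (2S)-2-[2,4-bis(triisopropylsilyloxy)phenyl]-7-methoxy-8-(3-methylbut-2-en-1-yl)-2,3-dihydro-5H-chromen-5-one (ortho-quinone methide, C4=C4a and C5=O) | COC1=CC(=O)C2=CC[C@@H](c3ccc(O[Si](C(C)C)(C(C)C)C(C)C)cc3O[Si](C(C)C)(C(C)C)C(C)C)OC2=C1CC=C(C)C | intermediate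
14 | (2S)-2-[2,4-bis(triisopropylsilyloxy)phenyl]-7-methoxy-8-(3-methylbut-2-en-1-yl)chroman-5-ol | COc1cc(O)c2c(c1CC=C(C)C)O[C@H](c1ccc(O[Si](C(C)C)(C(C)C)C(C)C)cc1O[Si](C(C)C)(C(C)C)C(C)C)CC2 | intermediate
15 | (2S)-2-(2,4-dihydroxyphenyl)-7-methoxy-8-(3-methylbut-2-en-1-yl)chroman-5-ol | COc1cc(O)c2c(c1CC=C(C)C)O[C@H](c1ccc(O)cc1O)CC2 | target

## Step count and least certain steps

Total: 9 steps. Longest linear sequence: 7 steps (steps 1, 2, 5, 6, 7, 8, 9; the ring-B branch through steps 3 and 4 is equally long).

**Step 7 (key step).** Three processes may interfere.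
- The O1 lone pair may attack the carbene to give a five-membered oxonium ylide, followed by a 1,2-shift of the electron-rich benzyl group. This competes with the six-membered insertion.
- An unstabilised acceptor carbene may discriminate poorly between the two enantiotopic hydrogens, or hydride transfer may become fully stepwise so that the zwitterion closes outside the chiral pocket.
- The carbene may dimerise.

Changing the ligand alters conditions only. The fallback avoids carbene chemistry; it sets out from 4 (with 6) and comes back at 11. Chlorodiisopinocampheylborane and Et3N (two equivalents, the first consumed by the phenol; the antipode that gives the R carbinol; non-oxidative work-up) mediate aldol addition of the methyl ketone of 4 to aldehyde 6. This should give tert-butyl {2-[(3R)-3-[2,4-bis(triisopropylsilyloxy)phenyl]-3-hydroxypropanoyl]-3-hydroxy-5-methoxy-4-(3-methylbut-2-en-1-yl)phenyl} carbonate F1, with an enantiomeric purity that may need upgrading by crystallisation. Intramolecular Mitsunobu etherification (PPh3, DIAD, THF, 0 °C) then lets the free phenol displace the activated carbinol with inversion, closing ring C to 11.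

**Step 6.** The lithium enolate may attack the neighbouring carbonate at carbon (Baker–Venkataraman-type transfer) before it is trifluoroacetylated, or the carbonate may be lost during the amine/water stage. The fallback installs the carbonate after the enolate chemistry; it sets out from 8 and comes back at 10. Piperidine in CH2Cl2 removes the carbonate to give 1-{2-[2,4-bis(triisopropylsilyloxy)benzyloxy]-6-hydroxy-4-methoxy-3-(3-methylbut-2-en-1-yl)phenyl}ethanone F2. The phenoxide–enolate dianion (LiN(SiMe3)2, 2.2 equiv) is trifluoroacetylated to 1-{2-[2,4-bis(triisopropylsilyloxy)benzyloxy]-6-hydroxy-4-methoxy-3-(3-methylbut-2-en-1-yl)phenyl}-4,4,4-trifluorobutane-1,3-dione F3, which is not isolated and may rest as its cyclic hemiketal. The sulfonyl azide with Et3N converts it into 1-{2-[2,4-bis(triisopropylsilyloxy)benzyloxy]-6-hydroxy-4-methoxy-3-(3-methylbut-2-en-1-yl)phenyl}-2-diazoethanone F4. Boc2O with catalytic DMAP then gives 10.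

**Step 1.** O-alkylation and double alkylation may consume much of the material, because phenoxide alkylation with an allylic halide is only moderately C-selective. The fallback moves the prenyl group from oxygen to carbon by rearrangement; it sets out from 1 and comes back at 3. Mono-O-alkylation (2, K2CO3, acetone) gives 1-[2-hydroxy-4-methoxy-6-(3-methylbut-2-en-1-yloxy)phenyl]ethanone F5. Para-Claisen–Cope rearrangement with Eu(fod)3 (CHCl3, 60 °C) should carry the prenyl group through the ortho position to the position para to the ether oxygen, which is C3 of 3.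

**Step 2 (and the hindered etherification of step 5).** The carbonate may form at the wrong phenol or at both, since the selectivity rests only on a steric difference between two hydrogen-bonded hydroxyls. In step 5 the remaining phenol is then etherified next to the prenyl group, which is slow. The fallback fixes the regiochemistry by construction; it sets out from 1 and comes back at 8. The prenyl ether F5 is etherified with 7 (PPh3, DIAD) at its only, unhindered phenol to give 1-{2-[2,4-bis(triisopropylsilyloxy)benzyloxy]-4-methoxy-6-(3-methylbut-2-en-1-yloxy)phenyl}ethanone F6. Eu(fod)3-promoted para-Claisen–Cope rearrangement then places the prenyl group next to the benzyl ether oxygen and frees the other phenol, giving F2. Boc2O with catalytic DMAP gives 8.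

## Further compounds

F1 | step 7 | tert-butyl {2-[(3R)-3-[2,4-bis(triisopropylsilyloxy)phenyl]-3-hydroxypropanoyl]-3-hydroxy-5-methoxy-4-(3-methylbut-2-en-1-yl)phenyl} carbonate | COc1cc(OC(=O)OC(C)(C)C)c(C(=O)C[C@@H](O)c2ccc(O[Si](C(C)C)(C(C)C)C(C)C)cc2O[Si](C(C)C)(C(C)C)C(C)C)c(O)c1CC=C(C)C
F2 | step 6 | 1-{2-[2,4-bis(triisopropylsilyloxy)benzyloxy]-6-hydroxy-4-methoxy-3-(3-methylbut-2-en-1-yl)phenyl}ethanone | COc1cc(O)c(C(C)=O)c(c1CC=C(C)C)OCc1ccc(O[Si](C(C)C)(C(C)C)C(C)C)cc1O[Si](C(C)C)(C(C)C)C(C)C
F3 | step 6 | 1-{2-[2,4-bis(triisopropylsilyloxy)benzyloxy]-6-hydroxy-4-methoxy-3-(3-methylbut-2-en-1-yl)phenyl}-4,4,4-trifluorobutane-1,3-dione | COc1cc(O)c(C(=O)CC(=O)C(F)(F)F)c(c1CC=C(C)C)OCc1ccc(O[Si](C(C)C)(C(C)C)C(C)C)cc1O[Si](C(C)C)(C(C)C)C(C)C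
F4 | step 6 | 1-{2-[2,4-bis(triisopropylsilyloxy)benzyloxy]-6-hydroxy-4-methoxy-3-(3-methylbut-2-en-1-yl)phenyl}-2-diazoethanone | COc1cc(O)c(C(=O)C=[N+]=[N-])c(c1CC=C(C)C)OCc1ccc(O[Si](C(C)C)(C(C)C)C(C)C)cc1O[Si](C(C)C)(C(C)C)C(C)C
F5 | step 1 | 1-[2-hydroxy-4-methoxy-6-(3-methylbut-2-en-1-yloxy)phenyl]ethanone | CC(=O)c1c(O)cc(OC)cc1OCC=C(C)C
F6 | step 2 | 1-{2-[2,4-bis(triisopropylsilyloxy)benzyloxy]-4-methoxy-6-(3-methylbut-2-en-1-yloxy)phenyl}ethanone | CC(=O)c1c(OCC=C(C)C)cc(OC)cc1OCc1ccc(O[Si](C(C)C)(C(C)C)C(C)C)cc1O[Si](C(C)C)(C(C)C)C(C)C
A1 | alternative 1 | 3-methoxy-2-(3-methylbut-2-en-1-yl)cyclobut-2-en-1-one | COC1=C(CC=C(C)C)C(=O)C1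
A2 | alternative 1 | {[(5R)-5-[2,4-bis(methoxymethoxy)phenyl]-5-(tert-butyldimethylsilyloxy)pent-1-yn-1-yl]oxy}triisopropylsilane | CC(C)[Si](OC#CCC[C@@H](O[Si](C)(C)C(C)(C)C)c1ccc(OCOC)cc1OCOC)(C(C)C)C(C)C
A3 | alternative 1 | 2-[(3R)-3-[2,4-bis(methoxymethoxy)phenyl]-3-(tert-butyldimethylsilyloxy)propyl]-5-methoxy-4-(3-methylbut-2-en-1-yl)-3-(triisopropylsilyloxy)phenol | COc1cc(O)c(CC[C@@H](O[Si](C)(C)C(C)(C)C)c2ccc(OCOC)cc2OCOC)c(O[Si](C(C)C)(C(C)C)C(C)C)c1CC=C(C)C
A4 | alternative 2 | 3-(tert-butyldimethylsilyloxy)-2-(hydroxymethyl)-5-methoxy-6-(3-methylbut-2-en-1-yl)phenol | COc1cc(O[Si](C)(C)C(C)(C)C)c(CO)c(O)c1CC=C(C)C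
A5 | alternative 2 | 5-(tert-butyldimethylsilyloxy)-2-vinylphenol | C=Cc1ccc(O[Si](C)(C)C(C)(C)C)cc1O
A6 | alternative 2 | 5-(tert-butyldimethylsilyloxy)-2-[(2S)-5-(tert-butyldimethylsilyloxy)-7-methoxy-8-(3-methylbut-2-en-1-yl)chroman-2-yl]phenol | COc1cc(O[Si](C)(C)C(C)(C)C)c2c(c1CC=C(C)C)O[C@H](c1ccc(O[Si](C)(C)C(C)(C)C)cc1O)CC2
A7 | alternative 3 | 4-{(1S)-1-[3-methoxy-2-(3-methylbut-2-en-1-yl)-5-(triisopropylsilyloxy)phenoxy]prop-2-yn-1-yl}-1,3-phenylene bis(2,2-dimethylpropanoate) | COc1cc(O[Si](C(C)C)(C(C)C)C(C)C)cc(O[C@H](c2ccc(OC(=O)C(C)(C)C)cc2OC(=O)C(C)(C)C)C#C)c1CC=C(C)C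
A8 | alternative 3 | 4-[(2S)-7-methoxy-8-(3-methylbut-2-en-1-yl)-5-(triisopropylsilyloxy)-2H-chromen-2-yl]-1,3-phenylene bis(2,2-dimethylpropanoate) | COc1cc(O[Si](C(C)C)(C(C)C)C(C)C)c2c(c1CC=C(C)C)O[C@H](c1ccc(OC(=O)C(C)(C)C)cc1OC(=O)C(C)(C)C)C=C2
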